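**Strategy.** The bicyclo[4.4.1]undecene formed by rings A and B (the two seven-membered rings that share the one-carbon bridge Cc between the bridgehead CH Cb and the olefinic bridgehead Cd) is made by rearranging an ordinary 6-6-6 hydrophenanthrene in which Cc is still an angular CH2OTf on Cb. Ionisation with participation of the homoallylic Cd=C alkene inserts Cc into the Cb–Cd fusion bond, so rings A and B each grow from six to seven atoms, and the bridgehead cation is discharged by a semipinacol 1,2-hydride shift from the adjacent silyloxy carbon Ca. The precursor arises from a citronellal-derived ring C and a cyclohexanedione by Claisen rearrangement and Suzuki closure.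

Key step: step 16

Remark: ring C is the cyclohexene; Ca is the carbon that ends as C=CH2; rings A' and B' are the six-membered precursors of rings A and B; R = (2S,5E)-7-[(tert-butyldiphenylsilyl)oxy]-6-methylhept-5-en-2-yl. It is assumed that the side-chain stereocentre is taken unchanged from (S)-citronellal.

Step 1
Reactants: 1 (S)-citronellal; 2 methyl vinyl ketone
Product: 3 (2S,3S)-3,7-dimethyl-2-(3-oxobutyl)oct-6-enal
Conditions: (S)-α,α-diphenylprolinol trimethylsilyl ether (5 mol%), ethyl 3,4-dihydroxybenzoate (20 mol%), neat, 4 °C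
Reagents that add atoms: none
Why: Enamine-catalysed Michael addition (Jørgensen–Hayashi type) in which the (S)-catalyst shields one face of the anti-(E)-enamine of 1, so the new α-stereocentre (later the ring C carbon that carries the side chain) is set by the catalyst next to the untouched citronellal stereocentre.

Step 2
Reactants: 3 (2S,3S)-3,7-dimethyl-2-(3-oxobutyl)oct-6-enal
Product: 4 (4S)-4-[(2S)-6-methylhept-5-en-2-yl]cyclohex-2-en-1-one
Conditions: KOH, Bu4NOH (cat.), THF/Et2O/H2O, reflux
Reagents that add atoms: none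
Why: Intramolecular aldol condensation (ring-closing half of a Robinson annulation) of the methyl ketone enolate onto the aldehyde gives the conjugated cyclohexenone, and the stereocentre should survive because cyclisation is faster than enolisation of the aldehyde.

Step 3
Reactants: 4 (4S)-4-[(2S)-6-methylhept-5-en-2-yl]cyclohex-2-en-1-one
Product: 5 (4S)-4-[(2S,5E)-7-hydroxy-6-methylhept-5-en-2-yl]cyclohex-2-en-1-one
Conditions: SeO2 (0.5 equiv), t-BuOOH (3 equiv), salicylic acid (10 mol%), CH2Cl2, rt
Reagents that add atoms: selenium dioxide O=[Se]=O (oxygen carrier, reoxidised by tert-butyl hydroperoxide CC(C)(C)OO)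
Why: Selenium dioxide allylic oxidation (ene reaction then [2,3]-shift, Sharpless conditions) attacks only the electron-rich trisubstituted alkene at its (E)-methyl group and so should give the (E)-allylic alcohol while the electron-poor enone alkene stays inert.

Step 4
Reactants: 5 (4S)-4-[(2S,5E)-7-hydroxy-6-methylhept-5-en-2-yl]cyclohex-2-en-1-one
Product: 6 (4S)-4-R-cyclohex-2-en-1-one
Conditions: TBDPSCl, imidazole, DMF, rt
Reagents that add atoms: tert-butyl(chloro)diphenylsilane CC(C)(C)[Si](Cl)(c1ccccc1)c1ccccc1
Why: Standard silylation of the primary allylic alcohol gives an ether that tolerates the later bases, organometallics and Lewis acids and is removed only in the last step.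

Step 5
Reactants: 6 (4S)-4-R-cyclohex-2-en-1-one
Product: 7 (4S)-2-iodo-4-R-cyclohex-2-en-1-one
Conditions: I2, pyridine, CH2Cl2, 0 °C to rt
Reagents that add atoms: iodine II
Why: Johnson α-iodination of an enone (pyridine conjugate addition, iodination of the enolate, elimination) places iodine on the α-carbon as the handle for the two-carbon unit of ring B.

Step 6
Reactants: 7 (4S)-2-iodo-4-R-cyclohex-2-en-1-one
Product: 8 (1R,4S)-2-iodo-1-methyl-4-R-cyclohex-2-en-1-ol (hydroxyl trans to R)
Conditions: MeLi, Et2O, −78 °C; aq. NH4Cl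
Reagents that add atoms: methyllithium [Li]C
Why: 1,2-Addition of methyllithium to the enone carbonyl (faster than iodine–lithium exchange at −78 °C) by axial attack on the half-chair should leave the hydroxyl pseudo-equatorial and trans to the side chain, setting the carbinol stereocentre by substrate control.

Step 7
Reactants: 8 (1R,4S)-2-iodo-1-methyl-4-R-cyclohex-2-en-1-ol
Product: 9 (1R,4S)-2-ethenyl-1-methyl-4-R-cyclohex-2-en-1-ol
Conditions: tributyl(vinyl)stannane, Pd(PPh3)4 (5 mol%), CuI (10 mol%), DMF, 50 °C
Reagents that add atoms: tributyl(vinyl)stannane C=C[Sn](CCCC)(CCCC)CCCC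
Why: Stille coupling of the alkenyl iodide (oxidative addition, CuI-assisted transmetalation, reductive elimination) installs the vinyl group without touching the tertiary allylic alcohol or its stereocentre.

Step 8
Reactants: 10 diethyl 3-oxoheptanedioate
Product: 11 ethyl 2,6-dioxocyclohexane-1-carboxylate
Conditions: NaOEt, EtOH, reflux; then aq. HCl
Reagents that add atoms: none
Why: Dieckmann condensation in which the doubly activated methylene attacks the distal ester to close the six-membered ring, the product being drained as its strongly stabilised tricarbonyl enolate.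

Step 9
Reactants: 11 ethyl 2,6-dioxocyclohexane-1-carboxylate
Product: 12 ethyl 2-chloro-6-oxocyclohex-1-ene-1-carboxylate
Conditions: (COCl)2, DMF (cat.), CH2Cl2, 0 °C to rt
Reagents that add atoms: oxalyl chloride O=C(Cl)C(Cl)=O
Why: The enolised 1,3-dione is converted into its vinylogous acid chloride by the Vilsmeier reagent formed from oxalyl chloride and DMF, the standard route to β-chloro enones.

Step 10
Reactants: 9 (1R,4S)-2-ethenyl-1-methyl-4-R-cyclohex-2-en-1-ol; 12 ethyl 2-chloro-6-oxocyclohex-1-ene-1-carboxylate
Product: 14 ethyl 2,6-dioxo-1-[(1S,6S)-2-ethenyl-3-methyl-6-R-cyclohex-2-en-1-yl]cyclohexane-1-carboxylate, via allyl vinyl ether 13 (not isolated)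
Conditions: KH, THF, 0 °C; then 12, −78 to 0 °C; aq. NH4Cl; then PhMe, 80 °C
Reagents that add atoms: none
Why: Addition–elimination of the tertiary potassium alkoxide on the doubly activated β-chloro enone gives the allyl vinyl ether, whose Claisen [3,3] rearrangement delivers the dione carbon suprafacially to the ring C allyl terminus on the face of the breaking C–O bond (trans to R), so the ring B/C fusion CH is set by chirality transfer from the carbinol centre while the ring C alkene moves into its final tetrasubstituted position and the new quaternary carbon Cb is not yet stereogenic.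

Step 11
Reactants: 14 ethyl 2,6-dioxo-1-[(1S,6S)-2-ethenyl-3-methyl-6-R-cyclohex-2-en-1-yl]cyclohexane-1-carboxylate
Product: 15 ethyl (1R,2S)-2-hydroxy-6-oxo-1-[(1S,6S)-2-ethenyl-3-methyl-6-R-cyclohex-2-en-1-yl]cyclohexane-1-carboxylate (hydroxyl trans to the ester)
Conditions: (R)-2-methyl-CBS-oxazaborolidine (30 mol%), catecholborane (1.5 equiv), PhMe, −78 to −40 °C; pH 7 buffer
Reagents that add atoms: none
Why: Corey–Bakshi–Shibata reduction used as a group-selective desymmetrisation, in which the (R)-catalyst imposes the (S)-carbinol and hydride enters anti to the bulky ring C substituent, a combination only one of the two carbonyls can satisfy, so the Ca carbinol and the quaternary stereocentre Cb are both fixed under reagent control.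

Step 12
Reactants: 15 ethyl (1R,2S)-2-hydroxy-6-oxo-1-[ring C]cyclohexane-1-carboxylate
Product: 16 ethyl (1R,2S)-2-[(tert-butyldimethylsilyl)oxy]-6-oxo-1-[(1S,6S)-2-ethenyl-3-methyl-6-R-cyclohex-2-en-1-yl]cyclohexane-1-carboxylate
Conditions: TBSOTf, 2,6-lutidine, CH2Cl2, −78 °C
Reagents that add atoms: tert-butyldimethylsilyl trifluoromethanesulfonate CC(C)(C)[Si](C)(C)OS(=O)(=O)C(F)(F)F
Why: Silylation of the hindered secondary alcohol with the silyl triflate at low temperature is faster than enol silylation of the ketone and installs the silyloxy group that later terminates the cationic cascade.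

Step 13
Reactants: 16 ethyl (1R,2S)-2-[(tert-butyldimethylsilyl)oxy]-6-oxo-1-[ring C]cyclohexane-1-carboxylate
Product: 17 ethyl (1R,6S)-6-[(tert-butyldimethylsilyl)oxy]-2-[(trifluoromethylsulfonyl)oxy]-1-[(1S,6S)-2-ethenyl-3-methyl-6-R-cyclohex-2-en-1-yl]cyclohex-2-ene-1-carboxylate
Conditions: KN(SiMe3)2, THF, −78 °C; then PhNTf2, −78 to 0 °C
Reagents that add atoms: N-phenylbis(trifluoromethanesulfonimide) FC(F)(F)S(=O)(=O)N(c1ccccc1)S(=O)(=O)C(F)(F)F
Why: Deprotonation can occur only on the CH2 side of the ketone because the other α-carbon is quaternary, so trapping the potassium enolate gives a single enol triflate whose double bond is the future bridgehead alkene.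

Step 14
Reactants: 17 enol triflate
Product: 19 ethyl (4S,4aS,4bS,5S)-4-[(tert-butyldimethylsilyl)oxy]-8-methyl-5-R-2,3,4,4a,4b,5,6,7,9,10-decahydrophenanthrene-4a-carboxylate, via alkylborane 18 (not isolated)
Conditions: 9-borabicyclo[3.3.1]nonane (9-BBN), THF, rt; then PdCl2(dppf) (10 mol%), AsPh3 (10 mol%), Cs2CO3, DMF/THF/H2O, 50 °C, high dilution
Reagents that add atoms: none
Why: Anti-Markovnikov hydroboration by 9-BBN is selective for the monosubstituted vinyl group, and the resulting B-alkyl borane undergoes intramolecular Suzuki–Miyaura coupling with the enol triflate to close six-membered ring B' without creating a stereocentre.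

Step 15
Reactants: 19 tricyclic ester
Product: 20 (4S,4aR,4bS,5S)-4-[(tert-butyldimethylsilyl)oxy]-4a-(hydroxymethyl)-8-methyl-5-R-2,3,4,4a,4b,5,6,7,9,10-decahydrophenanthrene
Conditions: LiAlH4, Et2O, 0 °C to rt
Reagents that add atoms: none
Why: Hydride reduction of the neopentyl ester gives the primary alcohol, with silyl ethers and alkenes inert to LiAlH4.

Step 16
Reactants: 20 angular hydroxymethyl tricycle
Product: 22 bicyclo[4.4.1]undecenone fused to ring C (the target skeleton with C=O at Ca in place of C=CH2 and the side chain as R), via neopentyl triflate 21 (not isolated)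
Conditions: Tf2O, 2,6-di-tert-butyl-4-methylpyridine, CH2Cl2, −78 °C to rt; aq. NaHCO3
Reagents that add atoms: none
Why: Triflation of the neopentyl alcohol and warming ionise the axial CH2–OTf bond with anchimeric assistance of the homoallylic ring A' alkene (3-exo attack of Cd on Cc gives a cyclopropylcarbinyl cation), and reopening of the Cb–Cd bond completes a net 1,2-alkenyl shift that inserts Cc between Cb and Cd, so the two six-membered rings that shared the Cb–Cd bond become the seven-membered rings A and B with the bridgehead alkene already in place. The closest known reaction type is the homoallyl–cyclopropylcarbinyl–homoallyl rearrangement of angular sulfonyloxymethyl Δ-octalins (19-sulfonyloxy-Δ5-steroids to 5(10→19)abeo systems), here terminated by a semipinacol 1,2-hydride shift of a β-silyloxy carbocation. No ring is closed by a lasting new bond; the only closure is the transient cyclopropane (3-exo-trig), and rings A and B arise by one-carbon ring expansion of rings A' and B'. The only new stereocentre, the bridgehead CH at Cb, is fixed by the configuration of the quaternary Cb in 20, because Cd stays on the inner face and the migrating hydride must enter from the outer face (inversion). The step needs alkenyl migration instead of σ-migration or capture at other cationic sites, and hydride migration from Ca instead of ring-carbon migration; the axial C–OTf bond parallel to the alkene p-orbital secures the first, and the equatorial Ca–H antiperiplanar to the breaking Cb–Cd bond (silyloxy axial, trans to the CH2OTf) together with the oxocarbenium sink secures the second, after which triflate removes the silyl group and releases the ketone.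

Step 17
Reactants: 22 bicyclic ketone
Product: 23 tert-butyldiphenylsilyl ether of the target
Conditions: Ph3PCH3Br, KOtBu, THF, 0 to 45 °C
Reagents that add atoms: methylenetriphenylphosphorane C=P(c1ccccc1)(c1ccccc1)c1ccccc1 (from methyltriphenylphosphonium bromide C[P+](c1ccccc1)(c1ccccc1)c1ccccc1.[Br-])
Why: Wittig methylenation of the ketone with the non-stabilised ylide installs the exocyclic methylene, and the only α-stereocentre is the bridgehead Cb, which cannot epimerise.

Step 18
Reactants: 23 tert-butyldiphenylsilyl ether of the target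
Product: 24 CNP0289180.1 (target)
Conditions: Bu4NF, THF, rt
Reagents that add atoms: none
Why: Fluoride cleavage of the silyl ether liberates the primary (E)-allylic alcohol without touching the alkenes or stereocentres.

**Compound list**

1 | (S)-citronellal, (3S)-3,7-dimethyloct-6-enal | O=CC[C@@H](C)CCC=C(C)C | starting material
2 | methyl vinyl ketone | CC(=O)C=C | starting material
3 | (2S,3S)-3,7-dimethyl-2-(3-oxobutyl)oct-6-enal | O=C[C@@H](CCC(C)=O)[C@@H](C)CCC=C(C)C | intermediate
4 | (4S)-4-[(2S)-6-methylhept-5-en-2-yl]cyclohex-2-en-1-one | O=C1C=C[C@H]([C@@H](C)CCC=C(C)C)CC1 | intermediate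
5 | (4S)-4-[(2S,5E)-7-hydroxy-6-methylhept-5-en-2-yl]cyclohex-2-en-1-one | O=C1C=C[C@H]([C@@H](C)CC/C=C(\C)CO)CC1 | intermediate
6 | (4S)-4-R-cyclohex-2-en-1-one (silyl ether of 5) | O=C1C=C[C@H]([C@@H](C)CC/C=C(\C)CO[Si](c2ccccc2)(c2ccccc2)C(C)(C)C)CC1 | intermediate
7 | (4S)-2-iodo-4-R-cyclohex-2-en-1-one | O=C1C(I)=C[C@H]([C@@H](C)CC/C=C(\C)CO[Si](c2ccccc2)(c2ccccc2)C(C)(C)C)CC1 | intermediate
8 | (1R,4S)-2-iodo-1-methyl-4-R-cyclohex-2-en-1-ol, hydroxyl trans to R | C[C@]1(O)C(I)=C[C@H]([C@@H](C)CC/C=C(\C)CO[Si](c2ccccc2)(c2ccccc2)C(C)(C)C)CC1 | intermediate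
9 | (1R,4S)-2-ethenyl-1-methyl-4-R-cyclohex-2-en-1-ol | C[C@]1(O)C(C=C)=C[C@H]([C@@H](C)CC/C=C(\C)CO[Si](c2ccccc2)(c2ccccc2)C(C)(C)C)CC1 | intermediate
10 | diethyl 3-oxoheptanedioate | CCOC(=O)CC(=O)CCCC(=O)OCC | starting material
11 | ethyl 2,6-dioxocyclohexane-1-carboxylate | CCOC(=O)C1C(=O)CCCC1=O | intermediate
12 | ethyl 2-chloro-6-oxocyclohex-1-ene-1-carboxylate | CCOC(=O)C1=C(Cl)CCCC1=O | intermediate
13 | allyl vinyl ether from 9 and 12 (tertiary allyl ether of the enol of 11) | CCOC(=O)C1=C(O[C@@]2(C)C(C=C)=C[C@H]([C@@H](C)CC/C=C(\C)CO[Si](c3ccccc3)(c3ccccc3)C(C)(C)C)CC2)CCCC1=O | intermediate (not isolated)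
14 | ethyl 2,6-dioxo-1-[(1S,6S)-2-ethenyl-3-methyl-6-R-cyclohex-2-en-1-yl]cyclohexane-1-carboxylate | CCOC(=O)C1(C(=O)CCCC1=O)[C@@H]1C(C=C)=C(C)CC[C@H]1[C@@H](C)CC/C=C(\C)CO[Si](c2ccccc2)(c2ccccc2)C(C)(C)C | intermediate
15 | ethyl (1R,2S)-2-hydroxy-6-oxo-1-[(1S,6S)-2-ethenyl-3-methyl-6-R-cyclohex-2-en-1-yl]cyclohexane-1-carboxylate | CCOC(=O)[C@@]1([C@@H](O)CCCC1=O)[C@@H]1C(C=C)=C(C)CC[C@H]1[C@@H](C)CC/C=C(\C)CO[Si](c2ccccc2)(c2ccccc2)C(C)(C)C | intermediate
16 | tert-butyldimethylsilyl ether of 15 | CCOC(=O)[C@@]1([C@@H](O[Si](C)(C)C(C)(C)C)CCCC1=O)[C@@H]1C(C=C)=C(C)CC[C@H]1[C@@H](C)CC/C=C(\C)CO[Si](c2ccccc2)(c2ccccc2)C(C)(C)C | intermediate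
17 | enol triflate of 16 (double bond toward the ring CH2) | CCOC(=O)[C@@]1([C@@H](O[Si](C)(C)C(C)(C)C)CCC=C1OS(=O)(=O)C(F)(F)F)[C@@H]1C(C=C)=C(C)CC[C@H]1[C@@H](C)CC/C=C(\C)CO[Si](c2ccccc2)(c2ccccc2)C(C)(C)C | intermediate
18 | B-alkyl-9-BBN adduct of 17 (boron on the terminal vinyl carbon) | CCOC(=O)[C@@]1([C@@H](O[Si](C)(C)C(C)(C)C)CCC=C1OS(=O)(=O)C(F)(F)F)[C@@H]1C(CCB2C3CCCC2CCC3)=C(C)CC[C@H]1[C@@H](C)CC/C=C(\C)CO[Si](c2ccccc2)(c2ccccc2)C(C)(C)C | intermediate (not isolated)
19 | ethyl (4S,4aS,4bS,5S)-4-[(tert-butyldimethylsilyl)oxy]-8-methyl-5-R-2,3,4,4a,4b,5,6,7,9,10-decahydrophenanthrene-4a-carboxylate (ester anti to H-4b, silyloxy trans to ester, R trans to C4a) | CCOC(=O)[C@]12[C@@H](O[Si](C)(C)C(C)(C)C)CCC=C1CCC1=C(C)CC[C@@H]([C@@H](C)CC/C=C(\C)CO[Si](c3ccccc3)(c3ccccc3)C(C)(C)C)[C@@H]12 | intermediate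
20 | 4a-hydroxymethyl analogue of 19 | OC[C@]12[C@@H](O[Si](C)(C)C(C)(C)C)CCC=C1CCC1=C(C)CC[C@@H]([C@@H](C)CC/C=C(\C)CO[Si](c3ccccc3)(c3ccccc3)C(C)(C)C)[C@@H]12 | intermediate
21 | trifluoromethanesulfonate of 20 | FC(F)(F)S(=O)(=O)OC[C@]12[C@@H](O[Si](C)(C)C(C)(C)C)CCC=C1CCC1=C(C)CC[C@@H]([C@@H](C)CC/C=C(\C)CO[Si](c3ccccc3)(c3ccccc3)C(C)(C)C)[C@@H]12 | intermediate (not isolated)
22 | bicyclo[4.4.1]undecenone fused to ring C: target skeleton with C=O at Ca and side chain R | O=C1CCC=C2CCC3=C(C)CC[C@@H]([C@@H](C)CC/C=C(\C)CO[Si](c4ccccc4)(c4ccccc4)C(C)(C)C)[C@@H]3[C@@H]1C2 | intermediate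
23 | tert-butyldiphenylsilyl ether of the target | C=C1CCC=C2CCC3=C(C)CC[C@@H]([C@@H](C)CC/C=C(\C)CO[Si](c4ccccc4)(c4ccccc4)C(C)(C)C)[C@@H]3[C@@H]1C2 | intermediate
24 | CNP0289180.1 | C=C1CCC=C2CCC3=C(C)CC[C@@H]([C@@H](C)CC/C=C(\C)CO)[C@@H]3[C@@H]1C2 | target

**Totals.** Total step count: 18. Longest linear sequence: 16 steps (steps 1–7 and 10–18).

**Steps most likely to fail**

Step 16 (key step). The cyclopropylcarbinyl cation may leak into the isomeric cyclopropylcarbinyl or cyclobutyl manifold, or lose a proton before the hydride shift, and the primary triflate may decompose before the alkene participates. The fallback sets out from 20 and comes back at 22 by splitting the cascade into two known operations. Compound 20 would be converted into the methanesulfonate of 20 F1 (MsCl, Et3N, CH2Cl2). F1 would be solvolysed under buffered conditions (KOAc, aqueous acetone, reflux), the homoallyl-to-cyclopropylcarbinyl solvolysis known for 19-mesyloxy-Δ5-steroids, to give the isolable cyclopropylcarbinol F2 (cyclopropane Cb–Cc–Cd, hydroxyl on the former alkene CH). F2 would then be ionised at the carbinol carbon with BF3·OEt2 in CH2Cl2 at −78 °C, so that ring opening and the semipinacol hydride shift start from a purified precursor at low temperature and give 22.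

Step 10. The hindered tertiary alkoxide may act as a base toward 12 or the tertiary dienyl alcohol may eliminate, and ion-pair return of the very stabilised enolate may erode facial fidelity. The fallback sets out from 9 and 11 and comes back at 14 by a Tsuji–Trost allylic alkylation. Compound 9 would be converted into the methyl carbonate of 9 F3 (n-BuLi, then ClCO2Me). F3 would be treated with Pd(PPh3)4 (zerovalent palladium) and 11 in THF: ionisation anti to the carbonate and attack of the soft tricarbonyl nucleophile anti to palladium at the less substituted allyl terminus should give 14 with net retention, the same face as in the Claisen route.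

Step 11. Discrimination between the two diastereotopic carbonyls may be poor if the remote stereocentres of ring C oppose the catalyst, and over-reduction to the diol is possible. The fallback sets out from 14 and comes back at 15 by substrate control and recycling. Compound 14 would be mono-reduced with NaBH4/CeCl3 in MeOH/THF at −78 °C, 15 would be separated by chromatography from the diastereomeric hydroxy ketone F4 (the other carbonyl reduced), and F4 would be returned to 14 by Dess–Martin oxidation.

**Further compounds**

F1 | step 16 | methanesulfonate of 20 | CS(=O)(=O)OC[C@]12[C@@H](O[Si](C)(C)C(C)(C)C)CCC=C1CCC1=C(C)CC[C@@H]([C@@H](C)CC/C=C(\C)CO[Si](c3ccccc3)(c3ccccc3)C(C)(C)C)[C@@H]12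
F2 | step 16 | cyclopropylcarbinol (cyclopropane Cb–Cc–Cd, hydroxyl on the adjacent ring A' carbon, silyloxy at Ca) | C1[C@]23[C@@H](O[Si](C)(C)C(C)(C)C)CC[C@H](O)[C@]12CCC1=C(C)CC[C@@H]([C@@H](C)CC/C=C(\C)CO[Si](c4ccccc4)(c4ccccc4)C(C)(C)C)[C@@H]13
F3 | step 10 | methyl carbonate of 9 | COC(=O)O[C@@]1(C)C(C=C)=C[C@H]([C@@H](C)CC/C=C(\C)CO[Si](c2ccccc2)(c2ccccc2)C(C)(C)C)CC1
F4 | step 11 | diastereomer of 15 with the other carbonyl reduced | CCOC(=O)[C@]1([C@H](O)CCCC1=O)[C@@H]1C(C=C)=C(C)CC[C@H]1[C@@H](C)CC/C=C(\C)CO[Si](c2ccccc2)(c2ccccc2)C(C)(C)C
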